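## The problem

The target is a flavonol, a 2-aryl-3-hydroxy-4H-chromen-4-one in which ring A, ring C and ring B are joined through sp2 carbons only. It has no stereocentre, so nothing has to be set and nothing can steer; the difficulty is regiochemical and lies in the order in which oxygens are introduced and unmasked. Ring A carries four oxygens in a 1,2,3,5 arrangement (O1 on C8a, OMe on C8, OH on C7, OH on C5). The middle one of three neighbours is methylated, one neighbour is the ring oxygen and the other two are free phenols, so the four must be told apart at the start. Ring C needs a hydroxyl on C3 next to the C4 carbonyl, and the classical oxidative closures of open-chain precursors tend to give five-membered benzofuranones when C5 bears oxygen. The prenyl ether on O4' is the fragile group. Its trisubstituted alkene reacts with carbenes, peroxy reagents and osmium, it is lost on hydrogenolysis, and strong Brønsted or Lewis acids ionise its allylic C–O bond. It must therefore be attached late, to the only free hydroxyl present, and the last unmasking of the 3-, 5- and 7-hydroxyls must be mild. The feature that the plan exploits is the position of C3 between C2 (which carries ring B and O1) and the C4 carbonyl. With C3 taken out, ring C is a 2-arylbenzofuran-3(2H)-one, whose silyl enol ether has an electron-rich C2=C3 bond flanked by two oxygens; an electrophilic one-carbon unit that arrives with a halogen can be put back into that bond and brings the C3 hydroxyl within reach.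

## Retrosynthesis

**Unmasking and the prenyl ether.** The last bonds cut are the three acetal C–O bonds of 19, which return the 3-, 5- and 7-hydroxyls of 20. Before them comes the O4'–CH2 bond, which divides 19 into phenol 17 and prenyl bromide 18. The prenyl group is attached this late because its alkene would survive neither the carbene of the key step nor the hydrogenolysis that frees O4'. Methoxymethyl acetals are preferred to benzyl or acyl groups on the other oxygens because they tolerate strong base and come off without hydrogen or Lewis acid. The forward steps must alkylate a single phenoxide and then cleave acetals without ionising the allylic ether.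

**Ring B phenol and the C3 oxygen.** 17 goes back to benzyl ether 16 (O–CH2Ph bond) and 16 to flavonol 15 (acetal on O3). The C3–O bond of 15 is traced to the C3–Br bond of 13. A halogen at C3 is preferred to direct oxidation of a C3–H flavone, which would need a strong base on a ring A that is itself prone to metalation between its two acetal groups. 13 is no smaller than 15, but it is exactly what the ring expansion delivers. The forward step must exchange bromine for oxygen without exposing the 3-bromochromone to hot hydroxide.

**One-carbon insertion.** In 13 the bonds C2–C3 and C3–C4 are cut and C3 is excised with its bromine. What remains is silyl enol ether 9, and the excised unit is bromoform 10 at the carbene oxidation level. The neighbouring cuts of ring C (O1–C2, C4–C4a, C3–C4) all need an open-chain precursor that already holds the C3 oxygen and must later be oxidised to the flavone level. This cut removes one carbon, keeps the bicycle closed and reaches the chromone oxidation state directly. It also turns the preference of C5-oxygenated systems for five-membered closure into an advantage. The forward reaction must add the carbene from 10 to the C2=C3 bond of 9 only (adduct 11), open the bond shared by the two small rings (ion pair 12) and lose the silyl group.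

**The benzofuran.** 9 is cut at O–Si and at its C2–C3 bond. The enolate 8 behind it arises from ester 7 when the benzylic carbon attacks the ester carbonyl. This is preferred to acid-mediated acylation of a ring A phenol, which is incompatible with the acetals and could close onto either of two ortho oxygens. The bond made here is the one the carbene later opens; its role is to place the aryl-bearing carbon and the carbonyl carbon in one enol ether. 7 has no ring C at all. The forward step needs deprotonation of a benzylic ether and O-silylation of 8.

**Joining ring A and ring B.** The O–CH2 bond of 7 is cut to phenol 5 and benzylic chloride 6. Both are stable, and this is the convergent point of the route. The forward step is an etherification of a chelated, flanked phenol.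

**Ring A.** In 5 the methyl on O3 is removed to give catechol 4. The C3–O bond of 4 is traced to the formyl group of 3, and that carbon to phenol 2, which comes from 1 by acetal formation on the two hydroxyls that are not locked to the ester. The ester of 1 makes this short: it is kept as C4 of 20, it differentiates the three phenols (the chelated one becomes O1), and it leaves only one ortho position for the formyl group. A formyl group in place of the ester would have to be spent on the methoxy-bearing carbon, and a carbonyl carbon would then have to be reinstalled. The forward steps are bis-etherification, ortho-specific formylation, aryl migration from carbon to oxygen, and methylation of the non-chelated hydroxyl.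

## Roads not taken

Alternative 1: Both ring C oxygens are traced to the C3=C4 alkene of flavene A1, with ring C already closed. In the forward step catalytic OsO4 (octavalent osmium) with N-methylmorpholine N-oxide adds syn across that alkene from the face opposite the C2 aryl group and gives diol A2.
- Merits: this is among the most dependable reactions available, it installs both oxygens in one operation, and its facial outcome is predictable.
- Weak points: three stereocentres are made only to be destroyed. From A2 the flavonol still needs a four-electron oxidation (C4 carbinol to ketone, then C2–C3 dehydrogenation) on a 4-hydroxyflavan whose electron-rich ring A makes the C4–O bond ionise easily. A1 is itself an air- and acid-sensitive 2H-chromene. The prenyl alkene cannot be present, so ring B needs the same benzyl detour as in the chosen plan.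
- Comparison: the key step of this road is more certain than the carbene insertion. Against that, the chosen plan delivers ring C at the chromone oxidation level with a handle on C3, carries no stereochemical ballast, and needs no redox adjustment after ring formation.

Alternative 2: Ring C is opened at C4–C4a to acid A3, in which the O1–C2 ether and the C3 oxygen are already in place. In the forward step trifluoroacetic anhydride forms a mixed anhydride that acylates the only free position ortho to the ether oxygen of ring A and closes ring C as flavanone A4.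
- Merits: intramolecular Friedel–Crafts acylation of a phloroglucinol-type ring is fast, metal-free and regiochemically unambiguous, and the C3 oxygen is present before the ring closes, which the chosen plan achieves only afterwards.
- Weak points: the acidic conditions exclude acetal protection, so O3, O5 and O7 carry benzyl groups and O4' a sulfonate. Removing the benzyl groups (hydrogen or BCl3) is incompatible with a prenyl ether, so a protecting-group exchange is needed near the end. The activated β-aryloxy acid can lose the phenol by elimination, and A4 can reopen by a retro-oxa-Michael reaction. A4 must still be dehydrogenated, and A3 needs two stereocentres that are later erased.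
- Comparison: the C–C bond formation is as reliable as any step in the chosen route. The chosen plan sets against it one protecting-group scheme that runs from step 1 to the end and a ring C that needs no dehydrogenation.

Alternative 3: Ring C is opened at C3–C4 to dialdehyde A5. In the forward step a triazolium-derived N-heterocyclic carbene with base turns the ring A aldehyde into an acyl anion equivalent that adds to the aliphatic aldehyde (crossed benzoin) and closes ring C as 3-hydroxyflavanone A6.
- Merits: the step is catalytic and redox-neutral and sets the C4 carbonyl and the C3 hydroxyl at once. The nucleophilic carbene leaves the prenyl alkene alone, so ring B can carry the prenyl ether from the start. If the step worked, the endgame (dehydrogenation, acetal removal) would be shorter than the five steps that follow the key step here.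
- Weak points: the ring A aldehyde is di-ortho-substituted and very electron-rich, hence a poor acyl anion donor. The aliphatic aldehyde is the better donor and would place the carbonyl on C3 and the hydroxyl on C4. A5 is an enolisable α-aryl α-aryloxy aldehyde prone to aldol reaction and air oxidation. Dehydrogenation of A6 must spare the prenyl alkene and avoid base-induced ring contraction.
- Comparison: this road is shorter on paper after ring closure. The chosen plan sets against it stable, easily purified intermediates (7, 9) and a ring expansion whose oxygen placement is fixed by the ester carbon, which becomes C4 without ambiguity.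

Key step: step 7

Assumption: 1, 6, 10 and 18 are commercial; ring A is drawn from ester 1 because its ester carbon is retained as C4 of 20.

## Route

Step 1
Reactants: 1 methyl 2,4,6-trihydroxybenzoate
Product: 2 methyl 2-hydroxy-4,6-bis(methoxymethoxy)benzoate
Conditions: MOMCl (2.2 equiv), iPr2NEt, CH2Cl2, 0 °C → rt
Reagents that add atoms: chloromethyl methyl ether, COCCl
Why: O-Alkylation with an oxocarbenium-type electrophile takes the para hydroxyl and one ortho hydroxyl, while the last hydroxyl stays locked in the hydrogen bond to the ester carbonyl and is left for later use as O1.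

Step 2
Reactants: 2 methyl 2-hydroxy-4,6-bis(methoxymethoxy)benzoate
Product: 3 methyl 3-formyl-2-hydroxy-4,6-bis(methoxymethoxy)benzoate
Conditions: MgCl2, Et3N, (CH2O)n, MeCN, reflux; aq. NH4Cl
Reagents that add atoms: paraformaldehyde (as formaldehyde), C=O
Why: Casnati–Skattebøl ortho-formylation: the magnesium phenoxide delivers formaldehyde only to the carbon ortho to the free hydroxyl (the other ortho position is the ester carbon), a second formaldehyde oxidises the benzylic alkoxide to the aldehyde, and the basic medium spares the acetals.

Step 3
Reactants: 3 methyl 3-formyl-2-hydroxy-4,6-bis(methoxymethoxy)benzoate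
Product: 4 methyl 2,3-dihydroxy-4,6-bis(methoxymethoxy)benzoate
Conditions: 30% H2O2 (1.2 equiv), NaOH (1 M), THF–H2O, 0 °C; Na2SO3, then NaH2PO4 to pH 6
Reagents that add atoms: hydrogen peroxide, OO
Why: Dakin oxidation of an ortho-hydroxybenzaldehyde: hydroperoxide adds to the formyl group, the aryl ring (helped by ortho and para alkoxy groups) migrates to oxygen and the formate is hydrolysed in the flask; the di-ortho-substituted methyl ester is too hindered to be saponified at 0 °C.

Step 4
Reactants: 4 methyl 2,3-dihydroxy-4,6-bis(methoxymethoxy)benzoate
Product: 5 methyl 2-hydroxy-3-methoxy-4,6-bis(methoxymethoxy)benzoate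
Conditions: NaH (2.1 equiv), DMF, 0 °C; MeI (1.0 equiv), 0 °C → rt; aq. NH4Cl
Reagents that add atoms: iodomethane, CI
Why: Regioselective O-alkylation of a catechol dianion: the O2 phenoxide is delocalised into the ester and chelated to sodium with the carbonyl, so the localised, more basic O3 phenoxide should take the single equivalent of iodomethane; the desired isomer keeps a chelated phenol, which distinguishes it from the other one.

Step 5
Reactants: 5 methyl 2-hydroxy-3-methoxy-4,6-bis(methoxymethoxy)benzoate, 6 4-(benzyloxy)benzyl chloride
Product: 7 methyl 2-{[4-(benzyloxy)phenyl]methoxy}-3-methoxy-4,6-bis(methoxymethoxy)benzoate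
Conditions: K2CO3, KI (cat.), DMF, 60 °C
Reagents that add atoms: none
Why: Williamson etherification; the 4-alkoxybenzyl chloride is a very reactive electrophile, and iodide catalysis in warm DMF makes up for the low nucleophilicity of the chelated, flanked phenoxide.

Step 6
Reactants: 7 methyl 2-{[4-(benzyloxy)phenyl]methoxy}-3-methoxy-4,6-bis(methoxymethoxy)benzoate
Product: 9 tert-butyl({2-[4-(benzyloxy)phenyl]-7-methoxy-4,6-bis(methoxymethoxy)-1-benzofuran-3-yl}oxy)dimethylsilane, via lithium benzofuran-3-olate 8 (not isolated)
Conditions: LiN(iPr)2 (3 equiv), THF, −78 → −20 °C; then TBSCl (3.5 equiv), DMPU, −20 °C → rt; aq. NaHCO3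
Reagents that add atoms: tert-butyldimethylsilyl chloride, CC(C)(C)[Si](C)(C)Cl
Why: Dieckmann-type intramolecular Claisen acylation: the amide base, held by the neighbouring ester, removes a proton from the ArO–CH2–Ar group, 5-exo-trig attack on the ester and loss of methoxide give the 2-arylbenzofuran-3(2H)-one, and this is deprotonated at once to the aromatic enolate 8, which drives the sequence forward; silylation on oxygen gives 9 and avoids handling the air-sensitive ketone.

Step 7
Reactants: 9 tert-butyl({2-[4-(benzyloxy)phenyl]-7-methoxy-4,6-bis(methoxymethoxy)-1-benzofuran-3-yl}oxy)dimethylsilane, 10 bromoform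
Product: 13 2-[4-(benzyloxy)phenyl]-3-bromo-8-methoxy-5,7-bis(methoxymethoxy)-4H-chromen-4-one, via gem-dibromocyclopropane adduct 11 (not isolated), via 4-silyloxybenzopyrylium bromide 12 (not isolated)
Conditions: CHBr3 (3 equiv), KOtBu (3 equiv, added slowly), toluene, −30 → 0 °C, then rt; aq. NaHCO3
Reagents that add atoms: none
Why: Proposed new method: The carbene released from 10 by α-elimination with KOtBu is electrophilic and should add to the most electron-rich π bond of 9, the C2=C3 enol ether bond that carries the furan oxygen, the silyloxy group and the 4-alkoxyphenyl ring, to give the cis-fused cyclopropane 11 (a concerted [2+1] closure of the three-membered ring). Ionisation of one C–Br bond is coupled to disrotatory opening of the bond shared by the two rings (cyclopropyl-to-allyl cation), pushed by the lone pairs of the silyloxy oxygen and of O1; the cation formed is the aromatic benzopyrylium ion of 12, so the six-membered ring arises by ring expansion and not by an exo or endo cyclisation. Bromide or the aqueous work-up then takes the silyl group from oxygen and leaves the 4-pyranone 13, in which the inserted carbon is C3 and keeps one bromine. The closest known reactions are the dihalocarbene ring expansion of cyclic silyl enol ethers to 2-halocycloalkenones and the Ciamician–Dennstedt expansion of indoles to 3-haloquinolines and of benzofurans to 3-halo-2H-chromenes; a 3-silyloxybenzofuran has not been used in either. No stereocentre remains: the two of 11 are cis by necessity and are erased on opening. The step needs chemoselectivity for the enol ether bond over the alkoxyarenes and benzylic ethers, which the two oxygen donors and the aryl group on that bond should provide, and cleavage of the internal cyclopropane bond, which alone leads to the doubly oxygen-stabilised aromatic cation. Slow addition of the base to 9 and 10 at low temperature keeps free alkoxide from attacking silicon before the carbene arrives.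

Step 8
Reactants: 13 2-[4-(benzyloxy)phenyl]-3-bromo-8-methoxy-5,7-bis(methoxymethoxy)-4H-chromen-4-one
Product: 15 2-[4-(benzyloxy)phenyl]-3-hydroxy-8-methoxy-5,7-bis(methoxymethoxy)-4H-chromen-4-one, via pinacol boronate 14 (not isolated)
Conditions: B2pin2, Pd2(dba)3, XPhos, KOAc, 1,4-dioxane, 90 °C; then 30% H2O2, aq. NaHCO3, THF, 0 °C → rt
Reagents that add atoms: bis(pinacolato)diboron (boron of 14), CC1(C)OB(OC1(C)C)B1OC(C)(C)C(C)(C)O1; hydrogen peroxide (oxygen of 15), OO
Why: Miyaura borylation of the vinylic C–Br bond (oxidative addition to zerovalent palladium, acetate-assisted transmetalation) gives 14, and buffered hydroperoxide oxidation (1,2-shift of C3 from boron to oxygen) gives the flavonol; the 3-bromochromone is never exposed to hot hydroxide, which would open or contract the pyranone ring.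

Step 9
Reactants: 15 2-[4-(benzyloxy)phenyl]-3-hydroxy-8-methoxy-5,7-bis(methoxymethoxy)-4H-chromen-4-one
Product: 16 2-[4-(benzyloxy)phenyl]-8-methoxy-3,5,7-tris(methoxymethoxy)-4H-chromen-4-one
Conditions: MOMCl, iPr2NEt, DMAP (cat.), CH2Cl2, 0 → 40 °C
Reagents that add atoms: chloromethyl methyl ether, COCCl
Why: Standard acetal protection of the enolic 3-hydroxyl, which would otherwise compete with O4' in the alkylation of step 11.

Step 10
Reactants: 16 2-[4-(benzyloxy)phenyl]-8-methoxy-3,5,7-tris(methoxymethoxy)-4H-chromen-4-one
Product: 17 2-(4-hydroxyphenyl)-8-methoxy-3,5,7-tris(methoxymethoxy)-4H-chromen-4-one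
Conditions: H2 (1 atm), 10% Pd/C, EtOAc–THF, rt
Reagents that add atoms: none
Why: Hydrogenolysis of the benzyl aryl ether; the tetrasubstituted, conjugated C2=C3 bond, the acetals and the aryl methyl ether are inert at one atmosphere and room temperature, and the bromine that would not survive has already been replaced.

Step 11
Reactants: 17 2-(4-hydroxyphenyl)-8-methoxy-3,5,7-tris(methoxymethoxy)-4H-chromen-4-one, 18 1-bromo-3-methylbut-2-ene (prenyl bromide)
Product: 19 8-methoxy-3,5,7-tris(methoxymethoxy)-2-{4-[(3-methylbut-2-en-1-yl)oxy]phenyl}-4H-chromen-4-one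
Conditions: K2CO3, acetone, 50 °C
Reagents that add atoms: none
Why: Williamson etherification (SN2 at the primary allylic carbon) of the only free phenol, whose anion is a vinylogous carboxylate; no other hydroxyl is available to compete.

Step 12
Reactants: 19 8-methoxy-3,5,7-tris(methoxymethoxy)-2-{4-[(3-methylbut-2-en-1-yl)oxy]phenyl}-4H-chromen-4-one
Product: 20 3,5,7-trihydroxy-8-methoxy-2-{4-[(3-methylbut-2-en-1-yl)oxy]phenyl}-4H-chromen-4-one (3,5,7-trihydroxy-8-methoxy-4'-prenyloxyflavone)
Conditions: HCl (ca. 1 M) in MeOH–THF, 0 → 40 °C, stopped at full conversion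
Reagents that add atoms: none
Why: Acid-catalysed acetal exchange with methanol removes the three methoxymethyl groups; the methoxymethyl oxocarbenium ion forms far more easily than a prenyl cation, and the O4' ether oxygen is deactivated by conjugation with the pyranone, so dilute acid at moderate temperature should spare the prenyl ether.

## Compound list

1 | methyl 2,4,6-trihydroxybenzoate | COC(=O)c1c(O)cc(O)cc1O | starting material
2 | methyl 2-hydroxy-4,6-bis(methoxymethoxy)benzoate | COC(=O)c1c(O)cc(OCOC)cc1OCOC | intermediate
3 | methyl 3-formyl-2-hydroxy-4,6-bis(methoxymethoxy)benzoate | COC(=O)c1c(O)c(C=O)c(OCOC)cc1OCOC | intermediate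
4 | methyl 2,3-dihydroxy-4,6-bis(methoxymethoxy)benzoate | COC(=O)c1c(O)c(O)c(OCOC)cc1OCOC | intermediate
5 | methyl 2-hydroxy-3-methoxy-4,6-bis(methoxymethoxy)benzoate | COC(=O)c1c(O)c(OC)c(OCOC)cc1OCOC | intermediate
6 | 4-(benzyloxy)benzyl chloride | ClCc1ccc(OCc2ccccc2)cc1 | starting material
7 | methyl 2-{[4-(benzyloxy)phenyl]methoxy}-3-methoxy-4,6-bis(methoxymethoxy)benzoate | COC(=O)c1c(OCc2ccc(OCc3ccccc3)cc2)c(OC)c(OCOC)cc1OCOC | intermediate
8 | lithium 2-[4-(benzyloxy)phenyl]-7-methoxy-4,6-bis(methoxymethoxy)-1-benzofuran-3-olate (formed in the flask) | COc1c(OCOC)cc(OCOC)c2c([O-])c(-c3ccc(OCc4ccccc4)cc3)oc12.[Li+] | intermediate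
9 | tert-butyl({2-[4-(benzyloxy)phenyl]-7-methoxy-4,6-bis(methoxymethoxy)-1-benzofuran-3-yl}oxy)dimethylsilane | COc1c(OCOC)cc(OCOC)c2c(O[Si](C)(C)C(C)(C)C)c(-c3ccc(OCc4ccccc4)cc3)oc12 | intermediate
10 | bromoform | BrC(Br)Br | starting material
11 | racemic, cis-fused 1a-[4-(benzyloxy)phenyl]-1,1-dibromo-6b-[(tert-butyldimethylsilyl)oxy]-3-methoxy-4,6-bis(methoxymethoxy)-1a,6b-dihydro-1H-cyclopropa[b][1]benzofuran (formed in the flask; one enantiomer drawn) | COc1c(OCOC)cc(OCOC)c2c1O[C@]1(c3ccc(OCc4ccccc4)cc3)C(Br)(Br)[C@]21O[Si](C)(C)C(C)(C)C | intermediate
12 | 2-[4-(benzyloxy)phenyl]-3-bromo-4-[(tert-butyldimethylsilyl)oxy]-8-methoxy-5,7-bis(methoxymethoxy)chromenylium bromide (formed in the flask) | COc1c(OCOC)cc(OCOC)c2c(O[Si](C)(C)C(C)(C)C)c(Br)c(-c3ccc(OCc4ccccc4)cc3)[o+]c12.[Br-] | intermediate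
13 | 2-[4-(benzyloxy)phenyl]-3-bromo-8-methoxy-5,7-bis(methoxymethoxy)-4H-chromen-4-one | COc1c(OCOC)cc(OCOC)c2c(=O)c(Br)c(-c3ccc(OCc4ccccc4)cc3)oc12 | intermediate
14 | 2-[4-(benzyloxy)phenyl]-8-methoxy-5,7-bis(methoxymethoxy)-3-(4,4,5,5-tetramethyl-1,3,2-dioxaborolan-2-yl)-4H-chromen-4-one (formed in the flask) | COc1c(OCOC)cc(OCOC)c2c(=O)c(B3OC(C)(C)C(C)(C)O3)c(-c3ccc(OCc4ccccc4)cc3)oc12 | intermediate
15 | 2-[4-(benzyloxy)phenyl]-3-hydroxy-8-methoxy-5,7-bis(methoxymethoxy)-4H-chromen-4-one | COc1c(OCOC)cc(OCOC)c2c(=O)c(O)c(-c3ccc(OCc4ccccc4)cc3)oc12 | intermediate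
16 | 2-[4-(benzyloxy)phenyl]-8-methoxy-3,5,7-tris(methoxymethoxy)-4H-chromen-4-one | COc1c(OCOC)cc(OCOC)c2c(=O)c(OCOC)c(-c3ccc(OCc4ccccc4)cc3)oc12 | intermediate
17 | 2-(4-hydroxyphenyl)-8-methoxy-3,5,7-tris(methoxymethoxy)-4H-chromen-4-one | COc1c(OCOC)cc(OCOC)c2c(=O)c(OCOC)c(-c3ccc(O)cc3)oc12 | intermediate
18 | 1-bromo-3-methylbut-2-ene | BrCC=C(C)C | starting material
19 | 8-methoxy-3,5,7-tris(methoxymethoxy)-2-{4-[(3-methylbut-2-en-1-yl)oxy]phenyl}-4H-chromen-4-one | COc1c(OCOC)cc(OCOC)c2c(=O)c(OCOC)c(-c3ccc(OCC=C(C)C)cc3)oc12 | intermediate
20 | 3,5,7-trihydroxy-8-methoxy-2-{4-[(3-methylbut-2-en-1-yl)oxy]phenyl}-4H-chromen-4-one | COc1c(O)cc(O)c2c(=O)c(O)c(-c3ccc(OCC=C(C)C)cc3)oc12 | target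

## Step count and least certain steps

Total step count: 12. Longest linear sequence: 12 steps, from 1 to 20; 6, 10 and 18 are bought and enter in steps 5, 7 and 11.

**Step 7 (key step, proposed new method).**
- What may go wrong: tert-butoxide may remove the silyl group before the carbene arrives, after which the free enolate is dibromomethylated on C2 (the abnormal Reimer–Tiemann course) instead of being cyclopropanated. Addition to a tetrasubstituted, heteroaromatic bond may be so slow that the carbene is consumed by base and solvent. Alkoxide may add to C2 of the 3-bromochromone once it has formed.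
- Fallback (known chemistry, sets out from 5, returns at 15, bypasses steps 5 to 8): ring C is built by an intramolecular Wittig reaction. Excess Ph3P=CH2 (THF, −78 °C → rt) converts the ester of 5 into 1-[2-hydroxy-3-methoxy-4,6-bis(methoxymethoxy)phenyl]-2-(triphenylphosphoranylidene)ethan-1-one F1. Acylation of its phenol with 4-(benzyloxy)benzoyl chloride (pyridine, toluene) gives 2-methoxy-3,5-bis(methoxymethoxy)-6-[(triphenylphosphoranylidene)acetyl]phenyl 4-(benzyloxy)benzoate F2, which on heating in the same flask olefinates its own ester carbonyl and closes to 2-[4-(benzyloxy)phenyl]-8-methoxy-5,7-bis(methoxymethoxy)-4H-chromen-4-one F3. Dimethyldioxirane (acetone–CH2Cl2, 0 °C) epoxidises C2=C3 to racemic 1a-[4-(benzyloxy)phenyl]-3-methoxy-4,6-bis(methoxymethoxy)-1a,7a-dihydro-7H-oxireno[2,3-b]chromen-7-one F4, and a trace of TsOH isomerises it to 15.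

**Step 6.**
- What may go wrong: deprotonation of the benzylic ether may be too slow because the 4-alkoxyphenyl ring lowers its kinetic acidity. The amide base may then metalate ring A between the two acetal groups or be consumed unproductively. The enol ether may also be lost by hydrolysis during isolation.
- Fallback (sets out from 5, returns at 9): the ring is closed with an ester-stabilised carbanion and ring B is attached afterwards.
  - Alkylation of 5 with methyl bromoacetate (K2CO3, DMF) gives methyl 3-methoxy-2-(2-methoxy-2-oxoethoxy)-4,6-bis(methoxymethoxy)benzoate F5.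
  - Dieckmann cyclisation (NaOMe, MeOH–THF), driven by an enolisable product, gives methyl 3-hydroxy-7-methoxy-4,6-bis(methoxymethoxy)-1-benzofuran-2-carboxylate F6.
  - Pinhey arylation with [4-(benzyloxy)phenyl]lead triacetate F7 (made from 4-(benzyloxy)phenylboronic acid and Pb(OAc)4) in pyridine–CHCl3 at 40 °C gives racemic methyl 2-[4-(benzyloxy)phenyl]-7-methoxy-4,6-bis(methoxymethoxy)-3-oxo-2,3-dihydro-1-benzofuran-2-carboxylate F8.
  - Krapcho dealkoxycarbonylation (LiCl, wet DMSO, 120 °C) gives racemic 2-[4-(benzyloxy)phenyl]-7-methoxy-4,6-bis(methoxymethoxy)-1-benzofuran-3(2H)-one F9.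
  - Silylation (TBSOTf, Et3N, CH2Cl2, 0 °C) gives 9.

**Step 8.**
- What may go wrong: the hindered C3–Br bond may undergo reductive debromination instead of borylation. Boronate 14 may suffer protodeboronation before it is oxidised. Base may add to C2 and open or contract the pyranone ring.
- Fallback (sets out from 13, returns at 15): the bromine is removed on purpose and the oxygen is brought in by epoxidation. Reduction of 13 with HCO2Na, Pd(OAc)2 and PPh3 (DMF, 80 °C) gives 2-[4-(benzyloxy)phenyl]-8-methoxy-5,7-bis(methoxymethoxy)-4H-chromen-4-one F3. Dimethyldioxirane converts it into racemic 1a-[4-(benzyloxy)phenyl]-3-methoxy-4,6-bis(methoxymethoxy)-1a,7a-dihydro-7H-oxireno[2,3-b]chromen-7-one F4, which a trace of TsOH isomerises to 15. This fallback makes no compound beyond F3 and F4.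

**Step 12.**
- What may go wrong: the acid needed for the slowest acetal (on O7, para to the carbonyl) may also ionise the allylic C–O bond, so that the prenyl group is lost or migrates to carbon.
- Fallback (sets out from 16, returns at 20): the acetals are exchanged for acetates before the prenyl group is introduced, so that the last unmasking is basic.
  - Methanolic HCl converts 16 into 2-[4-(benzyloxy)phenyl]-3,5,7-trihydroxy-8-methoxy-4H-chromen-4-one F10.
  - Ac2O, pyridine and DMAP give 2-[4-(benzyloxy)phenyl]-8-methoxy-4-oxo-4H-chromene-3,5,7-triyl triacetate F11.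
  - Hydrogenolysis (H2, 10% Pd/C, EtOAc) gives 2-(4-hydroxyphenyl)-8-methoxy-4-oxo-4H-chromene-3,5,7-triyl triacetate F12.
  - Mitsunobu etherification with 3-methylbut-2-en-1-ol (PPh3, diisopropyl azodicarboxylate, THF) gives 8-methoxy-2-{4-[(3-methylbut-2-en-1-yl)oxy]phenyl}-4-oxo-4H-chromene-3,5,7-triyl triacetate F13.
  - Methanolysis (K2CO3, MeOH, 0 °C, under argon) gives 20.

## Further compounds

F1 | step 7 | 1-[2-hydroxy-3-methoxy-4,6-bis(methoxymethoxy)phenyl]-2-(triphenylphosphoranylidene)ethan-1-one | COc1c(O)c(C(=O)C=P(c2ccccc2)(c2ccccc2)c2ccccc2)c(OCOC)cc1OCOC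
F2 | step 7 | 2-methoxy-3,5-bis(methoxymethoxy)-6-[(triphenylphosphoranylidene)acetyl]phenyl 4-(benzyloxy)benzoate | COc1c(OC(=O)c2ccc(OCc3ccccc3)cc2)c(C(=O)C=P(c2ccccc2)(c2ccccc2)c2ccccc2)c(OCOC)cc1OCOC
F3 | step 7 | 2-[4-(benzyloxy)phenyl]-8-methoxy-5,7-bis(methoxymethoxy)-4H-chromen-4-one | COc1c(OCOC)cc(OCOC)c2c(=O)cc(-c3ccc(OCc4ccccc4)cc3)oc12
F4 | step 7 | racemic 1a-[4-(benzyloxy)phenyl]-3-methoxy-4,6-bis(methoxymethoxy)-1a,7a-dihydro-7H-oxireno[2,3-b]chromen-7-one (one enantiomer drawn) | COc1c(OCOC)cc(OCOC)c2c1O[C@]1(c3ccc(OCc4ccccc4)cc3)O[C@@H]1C2=O
F5 | step 6 | methyl 3-methoxy-2-(2-methoxy-2-oxoethoxy)-4,6-bis(methoxymethoxy)benzoate | COC(=O)COc1c(OC)c(OCOC)cc(OCOC)c1C(=O)OC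
F6 | step 6 | methyl 3-hydroxy-7-methoxy-4,6-bis(methoxymethoxy)-1-benzofuran-2-carboxylate | COC(=O)c1oc2c(OC)c(OCOC)cc(OCOC)c2c1O
F7 | step 6 | [4-(benzyloxy)phenyl]lead triacetate | CC(=O)O[Pb](OC(C)=O)(OC(C)=O)c1ccc(OCc2ccccc2)cc1
F8 | step 6 | racemic methyl 2-[4-(benzyloxy)phenyl]-7-methoxy-4,6-bis(methoxymethoxy)-3-oxo-2,3-dihydro-1-benzofuran-2-carboxylate | COC(=O)C1(c2ccc(OCc3ccccc3)cc2)Oc2c(OC)c(OCOC)cc(OCOC)c2C1=O
F9 | step 6 | racemic 2-[4-(benzyloxy)phenyl]-7-methoxy-4,6-bis(methoxymethoxy)-1-benzofuran-3(2H)-one | O=C1C(c2ccc(OCc3ccccc3)cc2)Oc2c(OC)c(OCOC)cc(OCOC)c12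
F0 | step 8 | none | none
F10 | step 12 | 2-[4-(benzyloxy)phenyl]-3,5,7-trihydroxy-8-methoxy-4H-chromen-4-one | COc1c(O)cc(O)c2c(=O)c(O)c(-c3ccc(OCc4ccccc4)cc3)oc12
F11 | step 12 | 2-[4-(benzyloxy)phenyl]-8-methoxy-4-oxo-4H-chromene-3,5,7-triyl triacetate | COc1c(OC(C)=O)cc(OC(C)=O)c2c(=O)c(OC(C)=O)c(-c3ccc(OCc4ccccc4)cc3)oc12
F12 | step 12 | 2-(4-hydroxyphenyl)-8-methoxy-4-oxo-4H-chromene-3,5,7-triyl triacetate | COc1c(OC(C)=O)cc(OC(C)=O)c2c(=O)c(OC(C)=O)c(-c3ccc(O)cc3)oc12
F13 | step 12 | 8-methoxy-2-{4-[(3-methylbut-2-en-1-yl)oxy]phenyl}-4-oxo-4H-chromene-3,5,7-triyl triacetate | COc1c(OC(C)=O)cc(OC(C)=O)c2c(=O)c(OC(C)=O)c(-c3ccc(OCC=C(C)C)cc3)oc12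
A1 | alternative 1 | racemic 2-[4-(benzyloxy)phenyl]-8-methoxy-5,7-bis(methoxymethoxy)-2H-chromene (one enantiomer drawn) | COc1c(OCOC)cc(OCOC)c2C=C[C@@H](c3ccc(OCc4ccccc4)cc3)Oc12
A2 | alternative 1 | racemic 2,3-trans-3,4-cis-2-[4-(benzyloxy)phenyl]-8-methoxy-5,7-bis(methoxymethoxy)chromane-3,4-diol | COc1c(OCOC)cc(OCOC)c2[C@H](O)[C@H](O)[C@@H](c3ccc(OCc4ccccc4)cc3)Oc12
A3 | alternative 2 | racemic 3-[3,5-bis(benzyloxy)-2-methoxyphenoxy]-2-(benzyloxy)-3-[4-(tosyloxy)phenyl]propanoic acid, relative configuration as in A4 | COc1c(OCc2ccccc2)cc(OCc2ccccc2)cc1O[C@H](c1ccc(OS(=O)(=O)c2ccc(C)cc2)cc1)[C@H](C(=O)O)OCc1ccccc1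
A4 | alternative 2 | racemic trans-3,5,7-tris(benzyloxy)-8-methoxy-2-[4-(tosyloxy)phenyl]chroman-4-one | O=C1c2c(OCc3ccccc3)cc(OCc3ccccc3)c(OC)c2O[C@H](c2ccc(OS(=O)(=O)c3ccc(C)cc3)cc2)[C@H]1OCc1ccccc1
A5 | alternative 3 | racemic 3-methoxy-4,6-bis(methoxymethoxy)-2-{1-[4-(3-methylbut-2-enyloxy)phenyl]-2-oxoethoxy}benzaldehyde (one enantiomer drawn) | COc1c(OCOC)cc(OCOC)c(C=O)c1O[C@@H](C=O)c1ccc(OCC=C(C)C)cc1
A6 | alternative 3 | racemic trans-3-hydroxy-8-methoxy-5,7-bis(methoxymethoxy)-2-[4-(3-methylbut-2-enyloxy)phenyl]chroman-4-one | COc1c(OCOC)cc(OCOC)c2C(=O)[C@H](O)[C@@H](c3ccc(OCC=C(C)C)cc3)Oc12
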